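Retrosynthesis (labdane numbering): the angelate C6–O bond and the C14=C15 and C12=C13 double bonds are cut first, giving a 6α‑silyloxy 8α,12‑lactone. Its lactone C–O bond and the ring B bond C8–C9 are then cut together to a monocyclic keto‑enoate, and C6–C7, C5–H/C6–O and C10–C9 cuts lead back to 2,2,6‑trimethylcyclohexanone.
Forward: ring A is present from the start; the C10 quaternary centre, the C5–C6 unit and the C6–C8 chain are built on it and the C9–C11–C12 arm is raised to an enoate. Ring B closes last (step 10) together with a temporary γ‑lactone ring, which is opened and elaborated to the diene before esterification.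
Enabling feature: C8 is a methyl‑bearing tertiary carbinol whose oxygen stands 1,4 to C12 through C9 and C11 (the pattern O–C8–C9–C11–C12 of a γ‑hydroxy acid). A C8 methyl ketone tethered through C7–C6–C5–C10 to C9, the β‑carbon of a C9=C11–C12 enoate, is therefore a ketyl–olefin substrate that closes ring B at C8–C9.
Stereochemistry: C10 comes from ligand‑controlled allylation, C5 from hydrogen delivery by a boron tethered to the C9 arm, C6 from reagent‑controlled methallylboration, and C8 and C9 from the chair transition state of the key step on the trans‑diequatorial ring A template. The 12E geometry comes from a stabilised Wittig reaction and the Z‑angelate is carried in unchanged.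
Key step: step 10

Remark: the (R)‑configured ligand in step 2 is chosen by analogy with the established pairing of the (S)‑ligand with (S)‑2‑allyl‑2‑alkylcyclohexanones.

Step 1
Reactants: 1 2,2,6-trimethylcyclohexan-1-one; 2 allyl chloroformate
Product: 3 allyl 2,6,6-trimethylcyclohex-1-en-1-yl carbonate
Conditions: LiN(SiMe3)2, THF, 0 °C; then 2, −78 → 25 °C
Reagents that add atoms: none
Why: The ketone has a single enolisable position, so O‑acylation of its lithium enolate with the chloroformate (enol carbonate formation) should give the tetrasubstituted enol carbonate regiospecifically.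

Step 2
Reactants: 3 allyl 2,6,6-trimethylcyclohex-1-en-1-yl carbonate
Product: 4 (R)-2-allyl-2,6,6-trimethylcyclohexan-1-one
Conditions: Pd2(dba)3 (cat.), (R)-t-BuPHOX (cat.), THF, 25 °C
Reagents that add atoms: none
Why: Ionisation by zerovalent palladium and loss of CO2 give an allylpalladium enolate pair that recombines inside the chiral phosphinooxazoline pocket (decarboxylative asymmetric allylic alkylation of Tsuji–Trost type), which should set the quaternary C10 centre as R.

Step 3
Reactants: 4 (R)-2-allyl-2,6,6-trimethylcyclohexan-1-one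
Product: 5 (R)-1-allyl-1,3,3-trimethyl-2-methylidenecyclohexane
Conditions: Ph3PCH3Br, KOt-Bu, toluene, 110 °C
Reagents that add atoms: methyltriphenylphosphonium bromide, C[P+](c1ccccc1)(c1ccccc1)c1ccccc1.[Br-]
Why: Wittig methylenation with the ylide generated by KOt-Bu at high temperature is the usual answer to non‑enolisable hindered ketones and should turn the carbonyl into the exocyclic C5=C6 methylene without touching the allyl group or C10.

Step 4
Reactants: 5 (R)-1-allyl-1,3,3-trimethyl-2-methylidenecyclohexane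
Product: 7 3-[(1R,2S)-2-(hydroxymethyl)-1,3,3-trimethylcyclohexyl]propan-1-ol, via borepane 6 (not isolated)
Conditions: thexylborane (from BH3·THF and 2,3-dimethylbut-2-ene), THF, −20 → 25 °C; then NaOH, H2O2, 0 → 25 °C
Reagents that add atoms: hydrogen peroxide, OO
Why: The monosubstituted allyl alkene is hydroborated first and the resulting alkylborane then adds intramolecularly across the hindered 1,1‑disubstituted alkene (cyclic hydroboration of a 1,5‑diene), so boron goes to C6 and hydrogen should reach C5 from the face of the C9 tether, cis to the arm and trans to the C10 methyl, before oxidation converts both C–B bonds into C–O bonds with retention.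

Step 5
Reactants: 7 3-[(1R,2S)-2-(hydroxymethyl)-1,3,3-trimethylcyclohexyl]propan-1-ol
Product: 9 methyl 3-[(1R,2S)-2-(hydroxymethyl)-1,3,3-trimethylcyclohexyl]propanoate, via hydroxy acid 8 (not isolated)
Conditions: TEMPO (cat.), PhI(OAc)2, MeCN/H2O, 0 → 25 °C; then Me3SiCHN2, MeOH/toluene, 0 °C
Reagents that add atoms: water, O; trimethylsilyldiazomethane, C[Si](C)(C)C=[N+]=[N-]
Why: Oxoammonium (TEMPO) oxidation discriminates against the C6 carbinol, which is flanked by two quaternary carbons, so only the unhindered C12 alcohol should be taken to the carboxylic acid, which is then methylated by the diazoalkane (esterification).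

Step 6
Reactants: 9 methyl 3-[(1R,2S)-2-(hydroxymethyl)-1,3,3-trimethylcyclohexyl]propanoate
Product: 11 methyl 3-[(1R,2S)-2-[(1S)-1-hydroxy-3-methylbut-3-en-1-yl]-1,3,3-trimethylcyclohexyl]propanoate, via aldehyde 10 (not isolated)
Conditions: Dess–Martin periodinane, CH2Cl2, 0 °C; then (−)-Ipc2BOMe + CH2=C(CH3)CH2MgCl (premixed), Et2O, −78 °C; NaBO3·4H2O, THF/H2O
Reagents that add atoms: methallylmagnesium chloride, C=C(C)C[Mg]Cl
Why: Dess–Martin oxidation gives the configurationally fragile α‑branched aldehyde, which is trapped cold by reagent‑controlled asymmetric methallylboration (Brown allylation) through a closed six‑membered chair transition state, the borane derived from (+)-α‑pinene being expected to set C6 as S.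

Step 7
Reactants: 11 methyl 3-[(1R,2S)-2-[(1S)-1-hydroxy-3-methylbut-3-en-1-yl]-1,3,3-trimethylcyclohexyl]propanoate
Product: 12 methyl 3-[(1R,2S)-2-[(1S)-1-[(tert-butyldimethylsilyl)oxy]-3-methylbut-3-en-1-yl]-1,3,3-trimethylcyclohexyl]propanoate
Conditions: t-BuMe2SiOTf, 2,6-lutidine, CH2Cl2, −78 → 0 °C
Reagents that add atoms: tert-butyldimethylsilyl triflate, CC(C)(C)[Si](C)(C)OS(=O)(=O)C(F)(F)F
Why: Silylation with the triflate (silyl ether protection) masks the hindered C6 hydroxyl as a bulky non‑chelating group that should sit equatorial in the key step and survive enolate, ozone, SmI2, hydride and ylide chemistry.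

Step 8
Reactants: 12 methyl 3-[(1R,2S)-2-[(1S)-1-[(tert-butyldimethylsilyl)oxy]-3-methylbut-3-en-1-yl]-1,3,3-trimethylcyclohexyl]propanoate
Product: 15 methyl (2E)-3-[(1R,2S)-2-[(1S)-1-[(tert-butyldimethylsilyl)oxy]-3-methylbut-3-en-1-yl]-1,3,3-trimethylcyclohexyl]prop-2-enoate, via selenide 13 (not isolated), via selenoxide 14 (not isolated)
Conditions: LiN(i-Pr)2, THF, −78 °C, then PhSeBr; H2O2, pyridine, CH2Cl2, 0 → 25 °C
Reagents that add atoms: none
Why: The ester carries the only acidic C–H bonds, so its lithium enolate is selenenylated at C11 and the derived selenoxide should undergo syn‑elimination toward C9 (selenoxide elimination) to give the E‑configured C9=C11 enoate.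

Step 9
Reactants: 15 methyl (2E)-3-[(1R,2S)-2-[(1S)-1-[(tert-butyldimethylsilyl)oxy]-3-methylbut-3-en-1-yl]-1,3,3-trimethylcyclohexyl]prop-2-enoate
Product: 16 methyl (2E)-3-[(1R,2S)-2-[(1S)-1-[(tert-butyldimethylsilyl)oxy]-3-oxobutyl]-1,3,3-trimethylcyclohexyl]prop-2-enoate
Conditions: O3, CH2Cl2/MeOH, −78 °C; then Me2S, −78 → 25 °C
Reagents that add atoms: ozone, [O-][O+]=O
Why: Ozone reacts much faster with the electron‑rich 1,1‑disubstituted alkene than with the electron‑poor enoate, so titrated ozonolysis with reductive work‑up should unveil the C8 methyl ketone selectively.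

Step 10
Reactants: 16 methyl (2E)-3-[(1R,2S)-2-[(1S)-1-[(tert-butyldimethylsilyl)oxy]-3-oxobutyl]-1,3,3-trimethylcyclohexyl]prop-2-enoate
Product: 18 (3aR,5S,5aS,9aS,9bR)-5-[(tert-butyldimethylsilyl)oxy]-3a,6,6,9a-tetramethyldecahydronaphtho[2,1-b]furan-2(1H)-one, via hydroxy ester 17 (not isolated)
Conditions: SmI2, HMPA, t-BuOH, THF, −78 → 0 °C; then p-TsOH (cat.), CH2Cl2, 25 °C
Reagents that add atoms: none
Why: Electron transfer from SmI2 to the C8 methyl ketone gives a samarium ketyl whose carbon adds to C9, the β‑carbon of the enoate, after which a second electron transfer gives a samarium enolate that t-BuOH protonates at C11, and the C8 oxygen then acylates onto C12 with loss of methanol. The closest known reaction type is the SmI2‑mediated ketyl–olefin reductive cyclisation of ketones onto tethered α,β‑unsaturated esters with lactonisation of the resulting γ‑hydroxy ester. Ring B closes 6‑exo‑trig through a chair transition state and the lactone ring closes 5‑exo‑trig at the ester carbonyl. C9 is controlled by the ring A template, because with the C5 and C10 arms locked trans‑diequatorial and the C10 methyl axial the chair places C11 equatorial and cis to that methyl (9R), while C8 is controlled by the preference of the bulky solvated oxygen–samarium group for the equatorial position anti to the enoate, which puts C17 axial (8R, oxygen α). The step needs addition of the ketyl to C9 instead of plain reduction of either π‑system, 6‑exo over 7‑endo closure and face selectivity at C8, and these should be secured by the polarity match of the nucleophilic ketyl with the electron‑poor β‑carbon, by the four‑atom tether C7–C6–C5–C10 and by the equatorial non‑chelating 6α‑silyloxy group on the rigid ring A chair.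

Step 11
Reactants: 18 (3aR,5S,5aS,9aS,9bR)-5-[(tert-butyldimethylsilyl)oxy]-3a,6,6,9a-tetramethyldecahydronaphtho[2,1-b]furan-2(1H)-one
Product: 19 (3aR,5S,5aS,9aS,9bR)-5-[(tert-butyldimethylsilyl)oxy]-3a,6,6,9a-tetramethyldodecahydronaphtho[2,1-b]furan-2-ol (anomeric mixture)
Conditions: i-Bu2AlH, CH2Cl2, −78 °C; aq. potassium sodium tartrate
Reagents that add atoms: none
Why: One equivalent of i-Bu2AlH at low temperature should stop at the tetrahedral aluminate of the hindered lactone (partial lactone reduction), giving the lactol without touching the silyl ether.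

Step 12
Reactants: 19 (3aR,5S,5aS,9aS,9bR)-5-[(tert-butyldimethylsilyl)oxy]-3a,6,6,9a-tetramethyldodecahydronaphtho[2,1-b]furan-2-ol
Product: 20 (2E)-4-[(1R,2R,4S,4aS,8aS)-4-[(tert-butyldimethylsilyl)oxy]-2-hydroxy-2,5,5,8a-tetramethyldecahydronaphthalen-1-yl]-2-methylbut-2-enal
Conditions: Ph3P=C(CH3)CHO, toluene, 100 °C
Reagents that add atoms: 2-(triphenylphosphoranylidene)propanal, CC(C=O)=P(c1ccccc1)(c1ccccc1)c1ccccc1
Why: The lactol is in equilibrium with the C12 hydroxy aldehyde, which the formyl‑stabilised ylide should intercept in an E‑selective Wittig olefination under neutral conditions that leave the tertiary 8‑hydroxyl un‑ionised, placing C14 trans to C11.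

Step 13
Reactants: 20 (2E)-4-[(1R,2R,4S,4aS,8aS)-4-[(tert-butyldimethylsilyl)oxy]-2-hydroxy-2,5,5,8a-tetramethyldecahydronaphthalen-1-yl]-2-methylbut-2-enal
Product: 21 (1R,2R,4S,4aS,8aS)-4-[(tert-butyldimethylsilyl)oxy]-2,5,5,8a-tetramethyl-1-[(2E)-3-methylpenta-2,4-dien-1-yl]decahydronaphthalen-2-ol
Conditions: Ph3PCH3Br, KN(SiMe3)2, THF, −78 → 0 °C
Reagents that add atoms: methyltriphenylphosphonium bromide, C[P+](c1ccccc1)(c1ccccc1)c1ccccc1.[Br-]
Why: Wittig methylenation of the enal carbonyl, run cold with excess ylide to cover the free tertiary hydroxyl, should complete the 12E,14‑diene without disturbing the geometry of the trisubstituted alkene.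

Step 14
Reactants: 21 (1R,2R,4S,4aS,8aS)-4-[(tert-butyldimethylsilyl)oxy]-2,5,5,8a-tetramethyl-1-[(2E)-3-methylpenta-2,4-dien-1-yl]decahydronaphthalen-2-ol
Product: 22 (1R,2R,4S,4aS,8aS)-2,5,5,8a-tetramethyl-1-[(2E)-3-methylpenta-2,4-dien-1-yl]decahydronaphthalene-2,4-diol
Conditions: Bu4NF, THF, 25 → 50 °C
Reagents that add atoms: none
Why: Fluoride cleaves the silicon–oxygen bond of the hindered secondary silyl ether (desilylation) under non‑acidic conditions that the acid‑sensitive tertiary alcohol and diene should tolerate.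

Step 15
Reactants: 22 (1R,2R,4S,4aS,8aS)-2,5,5,8a-tetramethyl-1-[(2E)-3-methylpenta-2,4-dien-1-yl]decahydronaphthalene-2,4-diol; 23 angelic acid
Product: 25 (1S,3R,4R,4aS,8aS)-3-hydroxy-3,4a,8,8-tetramethyl-4-[(2E)-3-methylpenta-2,4-dien-1-yl]decahydronaphthalen-1-yl (2Z)-2-methylbut-2-enoate, via mixed anhydride 24 (not isolated)
Conditions: 2,4,6-trichlorobenzoyl chloride, Et3N, toluene, 25 °C; then 22, 80 °C
Reagents that add atoms: none
Why: The mixed anhydride of angelic acid (Yamaguchi‑type esterification run without a nucleophilic catalyst) should acylate the secondary 6α‑hydroxyl in preference to the tertiary 8α‑hydroxyl and do so without Z to E isomerisation to the tiglate.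

Compound list
1 | 2,2,6-trimethylcyclohexan-1-one (racemic) | CC1CCCC(C)(C)C1=O | starting material
2 | allyl chloroformate | C=CCOC(=O)Cl | starting material
3 | allyl 2,6,6-trimethylcyclohex-1-en-1-yl carbonate | C=CCOC(=O)OC1=C(C)CCCC1(C)C | intermediate
4 | (R)-2-allyl-2,6,6-trimethylcyclohexan-1-one | C=CC[C@@]1(C)CCCC(C)(C)C1=O | intermediate
5 | (R)-1-allyl-1,3,3-trimethyl-2-methylidenecyclohexane | C=CC[C@@]1(C)CCCC(C)(C)C1=C | intermediate
6 | B-thexyl borepane (boron bonded to C12 and C6; C5–H cis to the C9 methylene) | CC(C)C(C)(C)B1CCC[C@@]2(C)CCCC(C)(C)[C@@H]2C1 | intermediate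
7 | 3-[(1R,2S)-2-(hydroxymethyl)-1,3,3-trimethylcyclohexyl]propan-1-ol | OCCC[C@@]1(C)CCCC(C)(C)[C@@H]1CO | intermediate
8 | 3-[(1R,2S)-2-(hydroxymethyl)-1,3,3-trimethylcyclohexyl]propanoic acid | OC(=O)CC[C@@]1(C)CCCC(C)(C)[C@@H]1CO | intermediate
9 | methyl 3-[(1R,2S)-2-(hydroxymethyl)-1,3,3-trimethylcyclohexyl]propanoate | COC(=O)CC[C@@]1(C)CCCC(C)(C)[C@@H]1CO | intermediate
10 | methyl 3-[(1R,2S)-2-formyl-1,3,3-trimethylcyclohexyl]propanoate | COC(=O)CC[C@@]1(C)CCCC(C)(C)[C@@H]1C=O | intermediate
11 | methyl 3-[(1R,2S)-2-[(1S)-1-hydroxy-3-methylbut-3-en-1-yl]-1,3,3-trimethylcyclohexyl]propanoate | COC(=O)CC[C@@]1(C)CCCC(C)(C)[C@@H]1[C@@H](O)CC(C)=C | intermediate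
12 | tert-butyldimethylsilyl ether of 11 | COC(=O)CC[C@@]1(C)CCCC(C)(C)[C@@H]1[C@@H](O[Si](C)(C)C(C)(C)C)CC(C)=C | intermediate
13 | α-(phenylselanyl) ester of 12 (selenium on C11, mixture at C11) | COC(=O)C([Se]c1ccccc1)C[C@@]1(C)CCCC(C)(C)[C@@H]1[C@@H](O[Si](C)(C)C(C)(C)C)CC(C)=C | intermediate
14 | selenoxide of 13 | COC(=O)C([Se](=O)c1ccccc1)C[C@@]1(C)CCCC(C)(C)[C@@H]1[C@@H](O[Si](C)(C)C(C)(C)C)CC(C)=C | intermediate
15 | methyl (2E)-3-[(1R,2S)-2-[(1S)-1-[(tert-butyldimethylsilyl)oxy]-3-methylbut-3-en-1-yl]-1,3,3-trimethylcyclohexyl]prop-2-enoate | COC(=O)/C=C/[C@@]1(C)CCCC(C)(C)[C@@H]1[C@@H](O[Si](C)(C)C(C)(C)C)CC(C)=C | intermediate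
16 | methyl (2E)-3-[(1R,2S)-2-[(1S)-1-[(tert-butyldimethylsilyl)oxy]-3-oxobutyl]-1,3,3-trimethylcyclohexyl]prop-2-enoate | COC(=O)/C=C/[C@@]1(C)CCCC(C)(C)[C@@H]1[C@@H](O[Si](C)(C)C(C)(C)C)CC(C)=O | intermediate
17 | methyl 2-[(1R,2R,4S,4aS,8aS)-4-[(tert-butyldimethylsilyl)oxy]-2-hydroxy-2,5,5,8a-tetramethyldecahydronaphthalen-1-yl]acetate | COC(=O)C[C@@H]1[C@@]2(C)CCCC(C)(C)[C@@H]2[C@@H](O[Si](C)(C)C(C)(C)C)C[C@@]1(C)O | intermediate
18 | (3aR,5S,5aS,9aS,9bR)-5-[(tert-butyldimethylsilyl)oxy]-3a,6,6,9a-tetramethyldecahydronaphtho[2,1-b]furan-2(1H)-one (6α-silyloxy 8α,12-lactone) | O=C1C[C@@H]2[C@@]3(C)CCCC(C)(C)[C@@H]3[C@@H](O[Si](C)(C)C(C)(C)C)C[C@@]2(C)O1 | intermediate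
19 | corresponding lactol (2-ol, anomeric mixture) | OC1C[C@@H]2[C@@]3(C)CCCC(C)(C)[C@@H]3[C@@H](O[Si](C)(C)C(C)(C)C)C[C@@]2(C)O1 | intermediate
20 | (2E)-4-[(1R,2R,4S,4aS,8aS)-4-[(tert-butyldimethylsilyl)oxy]-2-hydroxy-2,5,5,8a-tetramethyldecahydronaphthalen-1-yl]-2-methylbut-2-enal | O=C/C(C)=C/C[C@@H]1[C@@]2(C)CCCC(C)(C)[C@@H]2[C@@H](O[Si](C)(C)C(C)(C)C)C[C@@]1(C)O | intermediate
21 | (1R,2R,4S,4aS,8aS)-4-[(tert-butyldimethylsilyl)oxy]-2,5,5,8a-tetramethyl-1-[(2E)-3-methylpenta-2,4-dien-1-yl]decahydronaphthalen-2-ol | C=C/C(C)=C/C[C@@H]1[C@@]2(C)CCCC(C)(C)[C@@H]2[C@@H](O[Si](C)(C)C(C)(C)C)C[C@@]1(C)O | intermediate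
22 | (1R,2R,4S,4aS,8aS)-2,5,5,8a-tetramethyl-1-[(2E)-3-methylpenta-2,4-dien-1-yl]decahydronaphthalene-2,4-diol (labda-12E,14-diene-6α,8α-diol) | C=C/C(C)=C/C[C@@H]1[C@@]2(C)CCCC(C)(C)[C@@H]2[C@@H](O)C[C@@]1(C)O | intermediate
23 | angelic acid, (2Z)-2-methylbut-2-enoic acid | C/C=C(/C)C(=O)O | starting material
24 | angelic 2,4,6-trichlorobenzoic anhydride | C/C=C(/C)C(=O)OC(=O)c1c(Cl)cc(Cl)cc1Cl | intermediate
25 | 6α-angeloyloxy-labda-12E,14-dien-8α-ol (5S,6S,8R,9R,10S) | C=C/C(C)=C/C[C@@H]1[C@@]2(C)CCCC(C)(C)[C@@H]2[C@@H](OC(=O)/C(C)=C\C)C[C@@]1(C)O | target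

Total step count: 15. Longest linear sequence: 15 steps (1 to 25; the route is linear).

Steps most likely to fail:

Step 10. The ketyl may add through the other chair, with the samarium‑bound oxygen axial, which would invert C8; alternatively the enoate or the ketone may simply be reduced without carbon–carbon bond formation. The fallback generates the C8 radical by hydrogen‑atom transfer instead of electron transfer. It sets out from 16, whose methyl ketone is converted with Et3SiOTf and Et3N into the triethylsilyl enol ether F1 (either enol ether regioisomer serves, since both give the same C8 radical). Fe(acac)3 and PhSiH3 in EtOH/ethylene glycol (metal‑hydride hydrogen‑atom‑transfer reductive olefin coupling) should then cyclise the tertiary α‑siloxy radical onto C9 to give the 8‑O‑triethylsilyl ester F2. HF·pyridine removes the tertiary triethylsilyl group and catalytic p-TsOH closes the lactone, so the route is rejoined at 18.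

Step 4. The ring‑closing hydroboration may be too slow at the alkene flanked by two quaternary carbons, so that untethered addition with poor facial selectivity at C5 competes. The fallback sets C5 by directed hydrogenation of an sp2 carbon. It sets out from 5: exhaustive hydroboration–oxidation with BH3·SMe2 gives the diol as a C5 mixture F3, which the step 5 reagents take through the acid mixture F4 to the hydroxy ester mixture F5. Dess–Martin oxidation gives the aldehyde mixture F6, and isopropenyl acetate with catalytic p-TsOH gives the enol acetate F7, in which C5 is planar and the mixture converges. Hydrogenation with [Ir(cod)(PCy3)(py)]PF6, directed by the ester carbonyl of the arm, should deliver hydrogen to C5 cis to the arm and give the acetate F8. K2CO3 in MeOH frees the alcohol and the route is rejoined at 9.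

Step 3. The ylide may fail to add to the carbonyl between two quaternary carbons, so that the ketone is returned. The fallback replaces olefination by addition and elimination. It sets out from 4: MeLi with CeCl3 gives the tertiary carbinol F9, whose configuration at the carbinol carbon is of no consequence. Burgess dehydration, for which only the new methyl group offers β‑hydrogens, gives the exocyclic alkene and the route is rejoined at 5.

Further compounds
F1 | step 10 | triethylsilyl enol ether of 16 (terminal regioisomer drawn) | COC(=O)/C=C/[C@@]1(C)CCCC(C)(C)[C@@H]1[C@@H](O[Si](C)(C)C(C)(C)C)CC(=C)O[Si](CC)(CC)CC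
F2 | step 10 | 8-O-triethylsilyl ether of 17 | COC(=O)C[C@@H]1[C@@]2(C)CCCC(C)(C)[C@@H]2[C@@H](O[Si](C)(C)C(C)(C)C)C[C@@]1(C)O[Si](CC)(CC)CC
F3 | step 4 | diol 7 as a mixture at C5 | OCCC[C@@]1(C)CCCC(C)(C)C1CO
F4 | step 4 | hydroxy acid 8 as a mixture at C5 | OC(=O)CC[C@@]1(C)CCCC(C)(C)C1CO
F5 | step 4 | hydroxy ester 9 as a mixture at C5 | COC(=O)CC[C@@]1(C)CCCC(C)(C)C1CO
F6 | step 4 | aldehyde 10 as a mixture at C5 | COC(=O)CC[C@@]1(C)CCCC(C)(C)C1C=O
F7 | step 4 | enol acetate of F6 (C5=C6, alkene geometry immaterial) | COC(=O)CC[C@@]1(C)CCCC(C)(C)C1=COC(C)=O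
F8 | step 4 | acetate of 9 | COC(=O)CC[C@@]1(C)CCCC(C)(C)[C@@H]1COC(C)=O
F9 | step 3 | (2R)-2-allyl-1,2,6,6-tetramethylcyclohexan-1-ol (mixture at C1) | C=CC[C@@]1(C)CCCC(C)(C)C1(C)O
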